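The data were generated by integration on assumed constants.

Temperature is the one setting that separates the two new flasks, Monday's being the hotter.

| flask | L | temperature | remark | time |
|---|---|---|---|---|
| noon | 0.46 M | 75 °C | run made earlier |  |
| midnight | 0.73 M | 90 °C | run made earlier |  |
| Monday's | 0.33 M | 100 °C |  | 1.5 h |
| Sunday's | 0.33 M | 80 °C |  | 1.5 h |

noon run (percent of the L charged)

| time / h | E / % |
|---|---|
| 0.333 | 8 |
| 0.500 | 8 |
| 1.00 | 8 |
| 2.50 | 15 |
| 5.00 | 19 |

midnight run (percent of the L charged)

| time / min | E / % |
|---|---|
| 25.0 | 22 |
| 50.0 | 28 |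
| 60.0 | 34 |
| 90.0 | 36 |
| 120 | 35 |

(scatter of a reading: 2 percentage points)

- the flask with the highest amount of E, in percent of the L charged ("all alike" if they lie within 1.5 percentage points) (Monday's / Sunday's / all alike)
- final E, as a percentage of the L charged, in Monday's
- final E, as a percentage of the L charged, in Sunday's

- what was read earlier has a scatter of 2 percentage points, one standard deviation
- a reading or a percentage of E counts all its forms, free or not

The midnight run levels off near 35.5%, so we follow the fraction of that ceiling still unmade, not the E made. At 25.0 min that fraction is 0.380, and the pace at which it shrinks, the logarithm of its inverse divided by the time, reads 2.32 h⁻¹ from this one reading. The last noon reading, held against the same ceiling, gives a slower 0.153 h⁻¹.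

With midnight's pace and ceiling, 0.0308 stays unmade after 1.5 h, which leaves 34.4% of E. If pace and ceiling both rise with temperature and do not depend on the charge of L, this is a floor for Monday's and a roof for Sunday's. The noon ceiling is at least its last reading, so if the ceiling also climbs in a straight line with temperature, our top for Monday's is 46.5%. For Sunday's, a straight line between the noon readings at 1.00 h and 2.50 h gives a floor of about 10.3% under the same conditions. Interpolating the logarithm of the pace gives 0.379 h⁻¹, and keeping midnight's ceiling gives our estimate of 15.4%.

The forecast also puts Monday's ahead, with 36% (24% to 50%) there, a central value inside our bracket, cautioning that “the ceiling may shift with temperature and concentration”, and with 17% (10% to 26%) for Sunday's, above our estimate.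

The flasks give 47.1% in Monday's, 0.60 percentage points over our top, which was built from readings with a scatter of 2 points, and 18.6% in Sunday's, 3.2 points over our estimate.

    L ⇌ E (K = 3.00, k = 4.50 × 10⁻⁴ s⁻¹, Ea = 99.0 kJ mol⁻¹, ΔH = −43.0 kJ mol⁻¹)
    E ⇌ G (K = 0.900, k = 6.50 × 10⁻⁵ s⁻¹, Ea = 125 kJ mol⁻¹, ΔH = −58.0 kJ mol⁻¹)
    G ⇌ L (k = 1.00 × 10⁻⁴ s⁻¹, Ea = 108 kJ mol⁻¹)
    L + E ⇌ X, settled at all times (K = 3.50 M⁻¹, ΔH = −5.00 kJ mol⁻¹)
    (constants at 100 °C)

Taking the 47.1% at 1.5 h as the mark for Monday's, that flask holds 43.7% of E at 0.750 h, so 0.0722 is unmade, less than the 0.176 that 2.32 h⁻¹ gives. The same flask stopped at 25 min holds 35.6%, so 0.244 is unmade there, against 0.380 at midnight's pace. Its own pace against that mark comes to 3.38 h⁻¹. At that time 33% of the charge in this stopped flask is still unbound L.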